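**Retrosynthetic overview**
- The target comes from its N,N'-bis(trifluoroacetyl) derivative by mild methanolysis in the same pot.
- Key disconnection: the C3–C3' bond and both N1–C2 bonds are cut in one operation. This gives two molecules of N-[4,5-dibromo-2-(bromoethynyl)phenyl]-2,2,2-trifluoroacetamide (new oxidative aminopalladation/homocoupling). Both C2–Br bonds arrive as the alkynyl bromide.
- The bromoalkyne comes from the silylalkyne (ipso-bromodesilylation), and that from the free aniline (N-trifluoroacetylation).
- The aryl–alkyne bond comes from 4,5-dibromo-2-iodoaniline plus ethynyltrimethylsilane (Sonogashira). The iodoaniline comes from 3,4-dibromoaniline (ortho-iodination).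
- Ring order: both benzene rings are bought with their bromines in place. The two pyrrole rings are closed last, together, in the step that also makes the biaryl bond.

Assumption: the given SMILES holds no stereodescriptor and the molecule has no stereocentre; the only possible stereogenic unit, the C3–C3' axis, is not defined in it, so the target is taken as drawn and the axis is left uncontrolled.

**Step 1**
Reactants: 1 3,4-dibromoaniline
Product: 2 4,5-dibromo-2-iodoaniline
Conditions: NIS (1.05 equiv), AcOH, rt, dark
Reagents that add atoms: N-iodosuccinimide, O=C1CCC(=O)N1I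
Why: Electrophilic aromatic iodination directed by NH2: the para position is blocked by bromine and C2 is squeezed between NH2 and Br, so iodine enters at C6; no stereocentre is formed.

**Step 2**
Reactants: 2 4,5-dibromo-2-iodoaniline; 3 ethynyltrimethylsilane
Product: 4 4,5-dibromo-2-[(trimethylsilyl)ethynyl]aniline
Conditions: PdCl2(PPh3)2 (2 mol %), CuI (4 mol %), Et3N (3 equiv), THF, rt
Reagents that add atoms: none
Why: Sonogashira coupling: at room temperature zerovalent palladium inserts into the carbon–iodine bond far faster than into the two aryl C–Br bonds, so only the iodide is replaced.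

**Step 3**
Reactants: 4 4,5-dibromo-2-[(trimethylsilyl)ethynyl]aniline
Product: 5 N-{4,5-dibromo-2-[(trimethylsilyl)ethynyl]phenyl}-2,2,2-trifluoroacetamide
Conditions: (CF3CO)2O (1.2 equiv), CH2Cl2, 0 °C to rt
Reagents that add atoms: trifluoroacetic anhydride, O=C(OC(=O)C(F)(F)F)C(F)(F)F
Why: N-Acylation with an anhydride: the trifluoroacetamide acidifies N–H for the later aminopalladation, blocks ring bromination and addition to the quinone, and is later removed by very mild methanolysis.

**Step 4**
Reactants: 5 N-{4,5-dibromo-2-[(trimethylsilyl)ethynyl]phenyl}-2,2,2-trifluoroacetamide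
Product: 6 N-[4,5-dibromo-2-(bromoethynyl)phenyl]-2,2,2-trifluoroacetamide
Conditions: NBS (1.1 equiv), AgNO3 (10 mol %), acetone, rt, dark; aqueous work-up
Reagents that add atoms: N-bromosuccinimide, O=C1CCC(=O)N1Br
Why: Silver-catalysed ipso-bromodesilylation of an alkynylsilane: Si-to-Ag exchange gives a silver acetylide that NBS brominates, while the doubly brominated anilide ring is too deactivated to react.

**Step 5**
Reactants: 6 N-[4,5-dibromo-2-(bromoethynyl)phenyl]-2,2,2-trifluoroacetamide (two molecules)
Product: 8 2,2',5,5',6,6'-hexabromo-1H,1'H-3,3'-biindole, via N,N'-bis(trifluoroacetyl)hexabromobiindole 7 (not isolated)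
Conditions: Pd(OAc)2 (10 mol %), 4,5-diazafluoren-9-one (12 mol %), 2,6-dimethyl-1,4-benzoquinone (0.6 equiv), NaOAc (20 mol %), 4 Å MS, MeCN (0.3 M), 45 °C; then MeOH, K2CO3 (20 mol %), rt
Reagents that add atoms: none
Why: Proposed new method: oxidative aminopalladation/homocoupling of a 1-bromoalkyne, a dimerising Cacchi-type annulation driven from divalent palladium: Pd(OAc)2 π-activates the bromoalkyne of 6; acetate-assisted anti 5-endo-dig attack of the amide nitrogen on the bromine-bearing carbon (the only closure the geometry allows) gives a 2-bromoindol-3-yl palladium acetate that cannot β-eliminate bromide, because that would need a 2,3-indolyne; this σ-aryl complex activates a second molecule of 6 in the same way; the hemilabile diazafluorenone holds the resulting bis(indol-3-yl)palladium cis, and it reductively eliminates the C3–C3' bond under the push of the π-acidic quinone; the quinone takes up the two electrons and the two AcOH released by the aminopalladations, so zerovalent palladium is re-oxidised while still quinone-bound instead of inserting into the C(sp)–Br or C(sp2)–Br bonds; copper is left out because it would N-alkynylate the amide with the bromoalkyne; methanolysis then strips the labile N-acyl groups of 7; no stereocentre is formed; the closest known reaction types are the aminopalladation/oxidative homocoupling of carbon-substituted 2-alkynylanilines to 2,2'-disubstituted 3,3'-biindoles and the base-induced 5-endo cyclisation of 2-(bromoethynyl)anilides to 2-bromoindoles.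

**Compound list**
1 | 3,4-dibromoaniline | Nc1ccc(Br)c(Br)c1 | starting material
2 | 4,5-dibromo-2-iodoaniline | Nc1cc(Br)c(Br)cc1I | intermediate
3 | ethynyltrimethylsilane | C#C[Si](C)(C)C | starting material
4 | 4,5-dibromo-2-[(trimethylsilyl)ethynyl]aniline | Nc1cc(Br)c(Br)cc1C#C[Si](C)(C)C | intermediate
5 | N-{4,5-dibromo-2-[(trimethylsilyl)ethynyl]phenyl}-2,2,2-trifluoroacetamide | O=C(Nc1cc(Br)c(Br)cc1C#C[Si](C)(C)C)C(F)(F)F | intermediate
6 | N-[4,5-dibromo-2-(bromoethynyl)phenyl]-2,2,2-trifluoroacetamide | O=C(Nc1cc(Br)c(Br)cc1C#CBr)C(F)(F)F | intermediate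
7 | 1,1'-(2,2',5,5',6,6'-hexabromo-3,3'-biindole-1,1'-diyl)bis(2,2,2-trifluoroethan-1-one) | Brc1cc2n(C(=O)C(F)(F)F)c(Br)c(-c3c(Br)n(C(=O)C(F)(F)F)c4cc(Br)c(Br)cc34)c2cc1Br | intermediate
8 | 2,2',5,5',6,6'-hexabromo-1H,1'H-3,3'-biindole | Brc1cc2[nH]c(Br)c(-c3c(Br)[nH]c4cc(Br)c(Br)cc34)c2cc1Br | target

**Total step count:** 5
**Longest linear sequence:** 5 steps (1, 2, 4, 5, 6, 8)

**Three steps most likely to fail**

(a) Step 5 (the proposed new step).
- Risks:
  - Protodepalladation of the mono-indolyl complex gives monomeric 2,5,6-tribromoindole.
  - Escaped zerovalent palladium inserts into the bromoalkyne and leads to 3-alkynylindoles or diynes.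
  - Reductive elimination from the hindered bis(indolyl) complex is slow.
- Fallback by known chemistry only, setting out from 4 and coming back at 8. K2CO3 in MeOH removes the silyl group of 4 to give 4,5-dibromo-2-ethynylaniline F1. CuI in DMF at 100 °C closes it by 5-endo-dig hydroamination to 5,6-dibromo-1H-indole F2. The established palladium-catalysed oxidative C3–H/C3–H dimerisation of free (NH) indoles (Pd(OCOCF3)2 cat., AgNO3, DMSO) gives 5,5',6,6'-tetrabromo-1H,1'H-3,3'-biindole F3. NBS (2.0 equiv, THF, −78 °C to 0 °C) then brominates the only activated positions left, C2 and C2', as is usual for 3-substituted indoles, and delivers 8.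

(b) Step 4.
- Risks: Si-to-Br exchange may be sluggish, and prolonged contact with monovalent silver may cyclise the anilide onto the alkyne.
- Fallback without any π-acidic metal, setting out from 5 and coming back at 6. Buffered fluoride (nBu4NF/AcOH 1:1, THF, 0 °C) removes the silyl group without touching the amide and gives N-(4,5-dibromo-2-ethynylphenyl)-2,2,2-trifluoroacetamide F4. The terminal C–H of this compound is brominated oxidatively and base-free with PhI(OAc)2/nBu4NBr in MeCN at rt to give 6.

(c) Step 1.
- Risks: some attack at the crowded C2 position, and di-iodination, would give isomers that are hard to separate.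
- Fallback that replaces electrophilic substitution by chelation-directed C–H palladation, setting out from 1 and coming back at 2. Ac2O converts 1 into N-(3,4-dibromophenyl)acetamide F5. Anilide-directed ortho-iodination (Pd(OAc)2 5 mol %, TsOH, NIS, toluene, rt) metalates only the less hindered ortho C–H and gives N-(4,5-dibromo-2-iodophenyl)acetamide F6. Hydrolysis (HCl, EtOH/H2O, reflux) returns 2.

**Further compounds**
F1 | step 5 | 4,5-dibromo-2-ethynylaniline | Nc1cc(Br)c(Br)cc1C#C
F2 | step 5 | 5,6-dibromo-1H-indole | Brc1cc2cc[nH]c2cc1Br
F3 | step 5 | 5,5',6,6'-tetrabromo-1H,1'H-3,3'-biindole | Brc1cc2[nH]cc(-c3c[nH]c4cc(Br)c(Br)cc34)c2cc1Br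
F4 | step 4 | N-(4,5-dibromo-2-ethynylphenyl)-2,2,2-trifluoroacetamide | O=C(Nc1cc(Br)c(Br)cc1C#C)C(F)(F)F
F5 | step 1 | N-(3,4-dibromophenyl)acetamide | CC(=O)Nc1ccc(Br)c(Br)c1
F6 | step 1 | N-(4,5-dibromo-2-iodophenyl)acetamide | CC(=O)Nc1cc(Br)c(Br)cc1I
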